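**Retrosynthetic overview**

1. Target ⇐ CBS reduction of the C3 ketone ⇐ oxidation of the allylic alcohol formed when the 14-membered ring is closed last, by a Nozaki–Hiyama–Kishi macrocyclization (C3–C4) of an aldehyde/(E)-vinyl iodide.
2. Seco compound ⇐ Negishi sp3–sp2 coupling (C8–C9) of a west alkylzinc (from iodide 15) with east diene 26, which carries a (Z)-vinyl iodide and an (E)-vinylstannane as masked vinyl iodide.
3. West fragment 15: the seven-membered methylene lactone (first ring) comes from acid-mediated opening of a Shi epoxide by an acrylic acid (sets C11 and C12); the E-alkene comes from carboalumination of an alkyne; C1 comes from (S)-limonene by ozonolysis.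
4. East fragment 26: from but-3-yn-1-ol by hydrozirconation/iodination, iodine–tin exchange and a Z-selective iodo-olefination.
5. Ring order: lactone ring (step 8), then the carbocycle (step 18).

Assumption: locants C1–C12 in the comments are those of the bicyclo[10.3.2] name of the target (C1 ring CH next to the methylidene carbon, C3 carbinol, C4=C5 and C7=C8 alkenes, C11 acetoxy carbon, C12 quaternary lactone carbon); the Shi ketone, Cp2Zr(H)Cl and (R)-2-methyl-CBS-oxazaborolidine are bought.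

**West fragment**

Step 1
Reactants: 1 (S)-limonene [(4S)-1-methyl-4-(prop-1-en-2-yl)cyclohex-1-ene]
Product: 3 (5S)-7,7-dimethoxy-5-(prop-1-en-2-yl)heptan-2-one, via keto aldehyde 2 (not isolated)
Conditions: O3 (1 equiv), CH2Cl2/MeOH, −78 °C; Me2S, −78 °C → rt; then p-TsOH (cat.), rt; NaHCO3
Reagents that add atoms: ozone, [O-][O+]=O; methanol, CO
Why: Ozonolysis with reductive work-up cleaves the electron-rich trisubstituted ring alkene much faster than the 1,1-disubstituted isopropenyl group, and brief acid catalysis in methanol acetalises the aldehyde but not the methyl ketone; the C1 stereocentre is carried over unchanged from (S)-limonene.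

Step 2
Reactants: 3 (5S)-7,7-dimethoxy-5-(prop-1-en-2-yl)heptan-2-one
Product: 5 (5S)-7,7-dimethoxy-5-(prop-1-en-2-yl)hept-1-yne, via enol phosphate 4 (not isolated)
Conditions: LiN(iPr)2, THF, −78 °C; ClP(O)(OEt)2, −78 → 0 °C; LiN(iPr)2 (2.3 equiv), −78 °C → rt; H2O
Reagents that add atoms: none
Why: Kinetic enolisation on the methyl side, O-phosphorylation and base-induced elimination of the enol phosphate (ketone-to-terminal-alkyne conversion) leave the acetal, the isopropenyl group and the remote stereocentre untouched.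

Step 3
Reactants: 5 (5S)-7,7-dimethoxy-5-(prop-1-en-2-yl)hept-1-yne
Product: 8 (3E,7S)-9,9-dimethoxy-4-methyl-7-(prop-1-en-2-yl)non-3-en-1-ol, via alkenylalane 6 (not isolated), via lithium alanate 7 (not isolated)
Conditions: AlMe3, Cp2ZrCl2 (20 mol %), CH2Cl2, 0 °C → rt; evaporate; n-BuLi, hexane/THF, −78 °C; ethylene oxide, −78 °C → rt; aq. KNaC4H4O6
Reagents that add atoms: trimethylaluminium, C[Al](C)C; ethylene oxide, C1CO1
Why: Zirconium-catalysed syn-carboalumination of the terminal alkyne (Negishi carboalumination) puts methyl on the internal carbon and aluminium on the terminus, and the derived alanate opens ethylene oxide with retention, so the trisubstituted alkene is E; the isolated isopropenyl group does not react.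

Step 4
Reactants: 8 (3E,7S)-9,9-dimethoxy-4-methyl-7-(prop-1-en-2-yl)non-3-en-1-ol
Product: 9 2-[(2R,3R)-3-[(3S)-5,5-dimethoxy-3-(prop-1-en-2-yl)pentyl]-3-methyloxiran-2-yl]ethan-1-ol
Conditions: Shi ketone (D-fructose-derived, 30 mol %), KHSO5 (as 2KHSO5·KHSO4·K2SO4, 1.4 equiv), K2CO3, Bu4NHSO4 (cat.), MeCN/CH2(OMe)2/aq. Na2B4O7 buffer, 0 °C
Reagents that add atoms: potassium peroxymonosulfate, [K+].[O-]S(=O)(=O)OO
Why: Shi asymmetric epoxidation, in which the chiral dioxirane attacks one face of the E-trisubstituted alkene through a spiro transition state, gives the (R,R)-epoxide under reagent control and leaves the much slower 1,1-disubstituted alkene.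

Step 5
Reactants: 9 2-[(2R,3R)-3-[(3S)-5,5-dimethoxy-3-(prop-1-en-2-yl)pentyl]-3-methyloxiran-2-yl]ethan-1-ol
Product: 10 (2R,3R)-2-[(3S)-5,5-dimethoxy-3-(prop-1-en-2-yl)pentyl]-3-(2-iodoethyl)-2-methyloxirane
Conditions: I2, PPh3, imidazole, CH2Cl2, 0 °C
Reagents that add atoms: iodine, II
Why: Appel-type iodination of the primary alcohol under imidazole buffering spares the trisubstituted epoxide and the acetal.

Step 6
Reactants: 10 (2R,3R)-2-[(3S)-5,5-dimethoxy-3-(prop-1-en-2-yl)pentyl]-3-(2-iodoethyl)-2-methyloxirane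
Product: 11 2-[(3S)-1-[(2R,3R)-3-(2-iodoethyl)-2-methyloxiran-2-yl]-5,5-dimethoxypentan-3-yl]prop-2-en-1-ol
Conditions: SeO2 (0.5 equiv), t-BuOOH (anhydrous, 3 equiv), CH2Cl2, 0 °C → rt
Reagents that add atoms: selenium dioxide (oxygen carrier), O=[Se]=O; tert-butyl hydroperoxide (terminal oxidant), CC(C)(C)OO
Why: Selenium dioxide allylic oxidation (ene reaction, then [2,3]-sigmatropic shift) hydroxylates the allylic methyl of the only alkene in preference to the allylic methine and returns the double bond to its original position.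

Step 7
Reactants: 11 2-[(3S)-1-[(2R,3R)-3-(2-iodoethyl)-2-methyloxiran-2-yl]-5,5-dimethoxypentan-3-yl]prop-2-en-1-ol
Product: 13 2-[(3S)-1-[(2R,3R)-3-(2-iodoethyl)-2-methyloxiran-2-yl]-5,5-dimethoxypentan-3-yl]prop-2-enoic acid, via enal 12 (not isolated)
Conditions: TEMPO (cat.), NaOCl (cat.), NaClO2, MeCN/phosphate buffer (pH 6.7), 35 °C
Reagents that add atoms: sodium chlorite, [Na+].[O-]Cl=O
Why: Oxoammonium oxidation of the allylic alcohol to the enal followed by chlorite (Pinnick-type) oxidation gives the acrylic acid at near-neutral pH, which spares epoxide, acetal and iodide.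

Step 8
Reactants: 13 2-[(3S)-1-[(2R,3R)-3-(2-iodoethyl)-2-methyloxiran-2-yl]-5,5-dimethoxypentan-3-yl]prop-2-enoic acid
Product: 14 (4S,7S)-4-(2,2-dimethoxyethyl)-7-[(1R)-1-hydroxy-3-iodopropyl]-7-methyl-3-methylideneoxepan-2-one
Conditions: CSA (10 mol %), CH2Cl2 (anhydrous), 0 °C → rt
Reagents that add atoms: none
Why: Acid-catalysed intramolecular epoxide opening, in which the carboxylic acid attacks the tertiary epoxide carbon in a 7-exo mode with inversion, sets C12 as S and frees the C11 hydroxyl with its R configuration retained.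

Step 9
Reactants: 14 (4S,7S)-4-(2,2-dimethoxyethyl)-7-[(1R)-1-hydroxy-3-iodopropyl]-7-methyl-3-methylideneoxepan-2-one
Product: 15 (1R)-1-[(2S,5S)-5-(2,2-dimethoxyethyl)-2-methyl-6-methylidene-7-oxooxepan-2-yl]-3-iodopropyl acetate
Conditions: Ac2O, pyridine, DMAP (cat.), CH2Cl2, rt
Reagents that add atoms: acetic anhydride, CC(=O)OC(C)=O
Why: DMAP-catalysed acylation installs the C11 acetate of the target on the only free hydroxyl.

**East fragment**

Step 10
Reactants: 16 but-3-yn-1-ol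
Product: 17 (but-3-yn-1-yloxy)(tert-butyl)dimethylsilane
Conditions: t-BuMe2SiCl, imidazole, CH2Cl2, 0 °C → rt
Reagents that add atoms: tert-butyldimethylsilyl chloride, C[Si](C)(Cl)C(C)(C)C
Why: Silyl protection of the alcohol allows the acetylide and vinyllithium chemistry that follows.

Step 11
Reactants: 17 (but-3-yn-1-yloxy)(tert-butyl)dimethylsilane
Product: 19 tert-butyldimethyl(pent-3-yn-1-yloxy)silane, via lithium acetylide 18 (not isolated)
Conditions: n-BuLi, THF, −78 °C; MeI, −78 °C → rt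
Reagents that add atoms: iodomethane, CI
Why: Deprotonation of the terminal alkyne and SN2 methylation of the acetylide give the methyl-capped alkyne.

Step 12
Reactants: 19 tert-butyldimethyl(pent-3-yn-1-yloxy)silane
Product: 21 tert-butyl{[(3E)-4-iodopent-3-en-1-yl]oxy}dimethylsilane, via alkenylzirconocene 20 (not isolated)
Conditions: Cp2Zr(H)Cl (2.2 equiv), THF, rt → 50 °C; I2, 0 °C
Reagents that add atoms: iodine, II
Why: Hydrozirconation is a syn addition which, under equilibrating conditions with excess reagent, places zirconium on the less hindered methyl-bearing carbon, and iodinolysis with retention gives the E-2-iodoalkene that becomes the C4=C5 unit.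

Step 13
Reactants: 21 tert-butyl{[(3E)-4-iodopent-3-en-1-yl]oxy}dimethylsilane
Product: 23 tert-butyldimethyl{[(3E)-4-(tributylstannyl)pent-3-en-1-yl]oxy}silane, via vinyllithium 22 (not isolated)
Conditions: t-BuLi (2.1 equiv), Et2O, −78 °C; Bu3SnCl, −78 °C → rt
Reagents that add atoms: tributyltin chloride, CCCC[Sn](Cl)(CCCC)CCCC
Why: Iodine–lithium exchange and stannylation both proceed with retention, which turns the E-vinyl iodide into a vinylstannane that is inert in the later Negishi coupling.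

Step 14
Reactants: 23 tert-butyldimethyl{[(3E)-4-(tributylstannyl)pent-3-en-1-yl]oxy}silane
Product: 24 (3E)-4-(tributylstannyl)pent-3-en-1-ol
Conditions: Bu4NF, THF, 0 °C → rt
Reagents that add atoms: none
Why: Fluoride-mediated desilylation frees the primary alcohol without touching the vinylstannane.

Step 15
Reactants: 24 (3E)-4-(tributylstannyl)pent-3-en-1-ol
Product: 25 (3E)-4-(tributylstannyl)pent-3-enal
Conditions: Dess–Martin periodinane, NaHCO3, CH2Cl2, 0 °C; used at once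
Reagents that add atoms: none
Why: Buffered Dess–Martin oxidation gives the β,γ-unsaturated aldehyde without acid-induced destannylation or migration of the double bond.

Step 16
Reactants: 25 (3E)-4-(tributylstannyl)pent-3-enal
Product: 26 tributyl[(2E,5Z)-6-iodohepta-2,5-dien-2-yl]stannane
Conditions: EtPPh3I, n-BuLi, THF, 0 °C; I2 (1.0 equiv), −78 °C; NaN(SiMe3)2, −20 °C; then 25, −78 → −20 °C
Reagents that add atoms: ethyltriphenylphosphonium iodide, CC[P+](c1ccccc1)(c1ccccc1)c1ccccc1.[I-]; iodine, II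
Why: Stork–Zhao-type Wittig olefination with the α-iodo ylide gives, under kinetic control, the Z-vinyl iodide (iodine cis to the chain), which fixes the C7=C8 geometry.

**Fragment union and ring closure**

Step 17
Reactants: 15 (1R)-1-[(2S,5S)-5-(2,2-dimethoxyethyl)-2-methyl-6-methylidene-7-oxooxepan-2-yl]-3-iodopropyl acetate; 26 tributyl[(2E,5Z)-6-iodohepta-2,5-dien-2-yl]stannane
Product: 29 (1R,4Z,7E)-8-iodo-4-methyl-1-[(2S,5S)-2-methyl-6-methylidene-7-oxo-5-(2-oxoethyl)oxepan-2-yl]nona-4,7-dien-1-yl acetate, via alkylzinc iodide 27 (not isolated), via coupled vinylstannane 28 (not isolated)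
Conditions: 15 (1.3 equiv), Zn dust, I2 (5 mol %), DMA, 40 °C; then 26, PdCl2(dppf) (5 mol %), THF, rt; then I2 (2.2 equiv), acetone/H2O, 0 °C → rt; aq. Na2S2O3
Reagents that add atoms: iodine, II; water, O
Why: Negishi cross-coupling joins the alkylzinc to the vinyl iodide with retention of the Z geometry (zerovalent palladium inserts only into the C–I bond), after which iodine cleaves the C–Sn bond with retention to the E-vinyl iodide and catalyses hydrolysis of the dimethyl acetal.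

Step 18
Reactants: 29 (1R,4Z,7E)-8-iodo-4-methyl-1-[(2S,5S)-2-methyl-6-methylidene-7-oxo-5-(2-oxoethyl)oxepan-2-yl]nona-4,7-dien-1-yl acetate
Product: 30 (1S,3RS,4E,7Z,11R,12S)-3-hydroxy-4,8,12-trimethyl-15-methylidene-14-oxo-13-oxabicyclo[10.3.2]heptadeca-4,7-dien-11-yl acetate (both C3 epimers)
Conditions: CrCl2 (10 equiv), NiCl2 (2 mol %), DMSO/THF, rt, syringe-pump addition to 2 mM
Reagents that add atoms: none
Why: Nozaki–Hiyama–Kishi macrocyclization, in which the alkenylchromium formed through nickel catalysis adds chemoselectively to the aldehyde, closes the 14-membered ring with the E-alkene intact; the new C3 centre is formed without reliable control and is corrected in steps 19 and 20.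

Step 19
Reactants: 30 (1S,3RS,4E,7Z,11R,12S)-3-hydroxy-4,8,12-trimethyl-15-methylidene-14-oxo-13-oxabicyclo[10.3.2]heptadeca-4,7-dien-11-yl acetate
Product: 31 (1S,4E,7Z,11R,12S)-4,8,12-trimethyl-15-methylidene-3,14-dioxo-13-oxabicyclo[10.3.2]heptadeca-4,7-dien-11-yl acetate
Conditions: Dess–Martin periodinane, NaHCO3, CH2Cl2, 0 °C
Reagents that add atoms: none
Why: Buffered Dess–Martin oxidation converts both C3 epimers into one enone without moving the skipped diene into conjugation.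

Step 20
Reactants: 31 (1S,4E,7Z,11R,12S)-4,8,12-trimethyl-15-methylidene-3,14-dioxo-13-oxabicyclo[10.3.2]heptadeca-4,7-dien-11-yl acetate
Product: 32 (1S,3S,4E,7Z,11R,12S)-3-hydroxy-4,8,12-trimethyl-15-methylidene-14-oxo-13-oxabicyclo[10.3.2]heptadeca-4,7-dien-11-yl acetate (target)
Conditions: (R)-2-methyl-CBS-oxazaborolidine (1 equiv), catecholborane, toluene/CH2Cl2, −78 °C; MeOH
Reagents that add atoms: none
Why: Corey–Bakshi–Shibata reduction, with the alkenyl group as the large substituent on the (R)-oxazaborolidine–borane complex, delivers hydride to one face of the enone and gives the 3S alcohol under reagent control, while the methylene lactone and acetate are inert at −78 °C.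

**Compound list**

1 | (S)-limonene, (4S)-1-methyl-4-(prop-1-en-2-yl)cyclohex-1-ene | CC1=CC[C@H](CC1)C(C)=C | starting material
2 | (3S)-6-oxo-3-(prop-1-en-2-yl)heptanal | O=CC[C@H](CCC(C)=O)C(C)=C | intermediate
3 | (5S)-7,7-dimethoxy-5-(prop-1-en-2-yl)heptan-2-one | COC(OC)C[C@H](CCC(C)=O)C(C)=C | intermediate
4 | diethyl (5S)-7,7-dimethoxy-5-(prop-1-en-2-yl)hept-1-en-2-yl phosphate | COC(OC)C[C@H](CCC(=C)OP(=O)(OCC)OCC)C(C)=C | intermediate
5 | (5S)-7,7-dimethoxy-5-(prop-1-en-2-yl)hept-1-yne | COC(OC)C[C@H](CCC#C)C(C)=C | intermediate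
6 | [(1E,5S)-7,7-dimethoxy-2-methyl-5-(prop-1-en-2-yl)hept-1-en-1-yl]dimethylalumane | COC(OC)C[C@H](CC/C(C)=C/[Al](C)C)C(C)=C | intermediate
7 | lithium butyl[(1E,5S)-7,7-dimethoxy-2-methyl-5-(prop-1-en-2-yl)hept-1-en-1-yl]dimethylaluminate | COC(OC)C[C@H](CC/C(C)=C/[Al-](C)(C)CCCC)C(C)=C.[Li+] | intermediate
8 | (3E,7S)-9,9-dimethoxy-4-methyl-7-(prop-1-en-2-yl)non-3-en-1-ol | COC(OC)C[C@H](CC/C(C)=C/CCO)C(C)=C | intermediate
9 | 2-[(2R,3R)-3-[(3S)-5,5-dimethoxy-3-(prop-1-en-2-yl)pentyl]-3-methyloxiran-2-yl]ethan-1-ol | OCC[C@H]1O[C@]1(C)CC[C@@H](CC(OC)OC)C(C)=C | intermediate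
10 | (2R,3R)-2-[(3S)-5,5-dimethoxy-3-(prop-1-en-2-yl)pentyl]-3-(2-iodoethyl)-2-methyloxirane | ICC[C@H]1O[C@]1(C)CC[C@@H](CC(OC)OC)C(C)=C | intermediate
11 | 2-[(3S)-1-[(2R,3R)-3-(2-iodoethyl)-2-methyloxiran-2-yl]-5,5-dimethoxypentan-3-yl]prop-2-en-1-ol | ICC[C@H]1O[C@]1(C)CC[C@@H](CC(OC)OC)C(=C)CO | intermediate
12 | 2-[(3S)-1-[(2R,3R)-3-(2-iodoethyl)-2-methyloxiran-2-yl]-5,5-dimethoxypentan-3-yl]prop-2-enal | ICC[C@H]1O[C@]1(C)CC[C@@H](CC(OC)OC)C(=C)C=O | intermediate
13 | 2-[(3S)-1-[(2R,3R)-3-(2-iodoethyl)-2-methyloxiran-2-yl]-5,5-dimethoxypentan-3-yl]prop-2-enoic acid | ICC[C@H]1O[C@]1(C)CC[C@@H](CC(OC)OC)C(=C)C(=O)O | intermediate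
14 | (4S,7S)-4-(2,2-dimethoxyethyl)-7-[(1R)-1-hydroxy-3-iodopropyl]-7-methyl-3-methylideneoxepan-2-one | C=C1C(=O)O[C@](C)([C@H](O)CCI)CC[C@H]1CC(OC)OC | intermediate
15 | (1R)-1-[(2S,5S)-5-(2,2-dimethoxyethyl)-2-methyl-6-methylidene-7-oxooxepan-2-yl]-3-iodopropyl acetate | C=C1C(=O)O[C@](C)([C@H](OC(C)=O)CCI)CC[C@H]1CC(OC)OC | intermediate
16 | but-3-yn-1-ol | C#CCCO | starting material
17 | (but-3-yn-1-yloxy)(tert-butyl)dimethylsilane | C#CCCO[Si](C)(C)C(C)(C)C | intermediate
18 | lithium 4-[(tert-butyldimethylsilyl)oxy]but-1-yn-1-ide | [Li]C#CCCO[Si](C)(C)C(C)(C)C | intermediate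
19 | tert-butyldimethyl(pent-3-yn-1-yloxy)silane | CC#CCCO[Si](C)(C)C(C)(C)C | intermediate
20 | chloro{(2E)-5-[(tert-butyldimethylsilyl)oxy]pent-2-en-2-yl}bis(cyclopentadienyl)zirconium | C/C(=C\CCO[Si](C)(C)C(C)(C)C)[Zr](Cl)(C1C=CC=C1)C1C=CC=C1 | intermediate
21 | tert-butyl{[(3E)-4-iodopent-3-en-1-yl]oxy}dimethylsilane | C/C(I)=C\CCO[Si](C)(C)C(C)(C)C | intermediate
22 | {(2Z)-5-[(tert-butyldimethylsilyl)oxy]pent-2-en-2-yl}lithium | C/C([Li])=C\CCO[Si](C)(C)C(C)(C)C | intermediate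
23 | tert-butyldimethyl{[(3E)-4-(tributylstannyl)pent-3-en-1-yl]oxy}silane | CCCC[Sn](CCCC)(CCCC)/C(C)=C/CCO[Si](C)(C)C(C)(C)C | intermediate
24 | (3E)-4-(tributylstannyl)pent-3-en-1-ol | CCCC[Sn](CCCC)(CCCC)/C(C)=C/CCO | intermediate
25 | (3E)-4-(tributylstannyl)pent-3-enal | CCCC[Sn](CCCC)(CCCC)/C(C)=C/CC=O | intermediate
26 | tributyl[(2E,5Z)-6-iodohepta-2,5-dien-2-yl]stannane | CCCC[Sn](CCCC)(CCCC)/C(C)=C/C/C=C(/C)I | intermediate
27 | {(3R)-3-acetoxy-3-[(2S,5S)-5-(2,2-dimethoxyethyl)-2-methyl-6-methylidene-7-oxooxepan-2-yl]propyl}zinc iodide | C=C1C(=O)O[C@](C)([C@H](OC(C)=O)CC[Zn]I)CC[C@H]1CC(OC)OC | intermediate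
28 | (1R,4Z,7E)-1-[(2S,5S)-5-(2,2-dimethoxyethyl)-2-methyl-6-methylidene-7-oxooxepan-2-yl]-4-methyl-8-(tributylstannyl)nona-4,7-dien-1-yl acetate | C=C1C(=O)O[C@](C)([C@H](OC(C)=O)CC/C(C)=C\C/C=C(\C)[Sn](CCCC)(CCCC)CCCC)CC[C@H]1CC(OC)OC | intermediate
29 | (1R,4Z,7E)-8-iodo-4-methyl-1-[(2S,5S)-2-methyl-6-methylidene-7-oxo-5-(2-oxoethyl)oxepan-2-yl]nona-4,7-dien-1-yl acetate | C=C1C(=O)O[C@](C)([C@H](OC(C)=O)CC/C(C)=C\C/C=C(\C)I)CC[C@H]1CC=O | intermediate
30 | (1S,3RS,4E,7Z,11R,12S)-3-hydroxy-4,8,12-trimethyl-15-methylidene-14-oxo-13-oxabicyclo[10.3.2]heptadeca-4,7-dien-11-yl acetate (C3 epimers) | C=C1C(=O)O[C@@]2(C)CC[C@H]1CC(O)/C(C)=C/C/C=C(/C)CC[C@H]2OC(C)=O | intermediate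
31 | (1S,4E,7Z,11R,12S)-4,8,12-trimethyl-15-methylidene-3,14-dioxo-13-oxabicyclo[10.3.2]heptadeca-4,7-dien-11-yl acetate | C=C1C(=O)O[C@@]2(C)CC[C@H]1CC(=O)/C(C)=C/C/C=C(/C)CC[C@H]2OC(C)=O | intermediate
32 | (1S,3S,4E,7Z,11R,12S)-3-hydroxy-4,8,12-trimethyl-15-methylidene-14-oxo-13-oxabicyclo[10.3.2]heptadeca-4,7-dien-11-yl acetate | C=C1C(=O)O[C@@]2(C)CC[C@H]1C[C@H](O)/C(C)=C/C/C=C(/C)CC[C@H]2OC(C)=O | target

**Step count and risks**

Total steps: 20. Longest linear sequence: 13 (steps 1–9 and 17–20); the east branch (steps 10–16, then 17–20) is 11 steps long.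

The three steps most likely to fail, with fallbacks:

The allylic oxidation of step 6 is run beside an acid-sensitive trisubstituted epoxide and a primary iodide, and selenium dioxide oxidations of isopropenyl groups give only moderate yields. The fallback sets out from 3 and puts the oxygen in first, when the isopropenyl group is the only alkene. SeO2/t-BuOOH on 3 gives the allylic alcohol (5S)-5-(3-hydroxyprop-1-en-2-yl)-7,7-dimethoxyheptan-2-one F1, and t-BuMe2SiCl/imidazole gives the silyl ether (5S)-5-{3-[(tert-butyldimethylsilyl)oxy]prop-1-en-2-yl}-7,7-dimethoxyheptan-2-one F2. The conditions of steps 2 to 5 then give in turn the alkyne tert-butyl({2-[(3S)-1,1-dimethoxyhept-6-yn-3-yl]prop-2-en-1-yl}oxy)dimethylsilane F3, the homoallylic alcohol (3E,7S)-7-{3-[(tert-butyldimethylsilyl)oxy]prop-1-en-2-yl}-9,9-dimethoxy-4-methylnon-3-en-1-ol F4, the epoxy alcohol 2-[(2R,3R)-3-[(3S)-3-{3-[(tert-butyldimethylsilyl)oxy]prop-1-en-2-yl}-5,5-dimethoxypentyl]-3-methyloxiran-2-yl]ethan-1-ol F5 and the epoxy iodide tert-butyl({2-[(3S)-1-[(2R,3R)-3-(2-iodoethyl)-2-methyloxiran-2-yl]-5,5-dimethoxypentan-3-yl]prop-2-en-1-yl}oxy)dimethylsilane F6. Bu4NF buffered with AcOH removes the silyl group, and the route is rejoined at 11.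

The lactonisation of step 8 needs a weakly nucleophilic carboxylic acid to open a tertiary epoxide in a 7-exo mode, and hydride shift to a ketone or elimination to an allylic alcohol can compete. The fallback sets out from 11 and leaves out step 7. CSA (cat.) in CH2Cl2 lets the more nucleophilic primary allylic hydroxyl open the epoxide at the tertiary carbon with inversion, giving the cyclic ether (1R)-1-[(2S,5S)-5-(2,2-dimethoxyethyl)-2-methyl-6-methylideneoxepan-2-yl]-3-iodopropan-1-ol F7. Ac2O/pyridine/DMAP gives (1R)-1-[(2S,5S)-5-(2,2-dimethoxyethyl)-2-methyl-6-methylideneoxepan-2-yl]-3-iodopropyl acetate F8. Oxidation of the ring CH2 that is both allylic and next to the ether oxygen with CrO3·3,5-dimethylpyrazole (CH2Cl2, −20 °C) installs the lactone carbonyl, and the route is rejoined at 15.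

The chromium-mediated ring closure of step 18 may give oligomers or simple reduction of the vinyl iodide at the dilution needed for a 14-membered ring. The fallback sets out from 28, which is isolated by leaving out the iodine stage of step 17. PPTS in wet acetone frees the aldehyde (1R,4Z,7E)-4-methyl-1-[(2S,5S)-2-methyl-6-methylidene-7-oxo-5-(2-oxoethyl)oxepan-2-yl]-8-(tributylstannyl)nona-4,7-dien-1-yl acetate F9. NaClO2/NaH2PO4 with a large excess of 2-methylbut-2-ene gives the acid 2-[(4S,7S)-7-[(1R,4Z,7E)-1-acetoxy-4-methyl-8-(tributylstannyl)nona-4,7-dien-1-yl]-7-methyl-3-methylidene-2-oxooxepan-4-yl]acetic acid F10. 1-Chloro-N,N,2-trimethylprop-1-en-1-amine converts it under neutral conditions into the acid chloride 2-[(4S,7S)-7-[(1R,4Z,7E)-1-acetoxy-4-methyl-8-(tributylstannyl)nona-4,7-dien-1-yl]-7-methyl-3-methylidene-2-oxooxepan-4-yl]acetyl chloride F11. A palladium-catalysed intramolecular acylation of the vinylstannane (Stille-type; Pd2(dba)3, P(2-furyl)3, toluene, 60 °C, high dilution) then closes the ring directly to the enone, so steps 18 and 19 are not needed and the route is rejoined at 31.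

**Further compounds**

F1 | step 6 | (5S)-5-(3-hydroxyprop-1-en-2-yl)-7,7-dimethoxyheptan-2-one | COC(OC)C[C@H](CCC(C)=O)C(=C)CO
F2 | step 6 | (5S)-5-{3-[(tert-butyldimethylsilyl)oxy]prop-1-en-2-yl}-7,7-dimethoxyheptan-2-one | COC(OC)C[C@H](CCC(C)=O)C(=C)CO[Si](C)(C)C(C)(C)C
F3 | step 6 | tert-butyl({2-[(3S)-1,1-dimethoxyhept-6-yn-3-yl]prop-2-en-1-yl}oxy)dimethylsilane | COC(OC)C[C@H](CCC#C)C(=C)CO[Si](C)(C)C(C)(C)C
F4 | step 6 | (3E,7S)-7-{3-[(tert-butyldimethylsilyl)oxy]prop-1-en-2-yl}-9,9-dimethoxy-4-methylnon-3-en-1-ol | COC(OC)C[C@H](CC/C(C)=C/CCO)C(=C)CO[Si](C)(C)C(C)(C)C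
F5 | step 6 | 2-[(2R,3R)-3-[(3S)-3-{3-[(tert-butyldimethylsilyl)oxy]prop-1-en-2-yl}-5,5-dimethoxypentyl]-3-methyloxiran-2-yl]ethan-1-ol | OCC[C@H]1O[C@]1(C)CC[C@@H](CC(OC)OC)C(=C)CO[Si](C)(C)C(C)(C)C
F6 | step 6 | tert-butyl({2-[(3S)-1-[(2R,3R)-3-(2-iodoethyl)-2-methyloxiran-2-yl]-5,5-dimethoxypentan-3-yl]prop-2-en-1-yl}oxy)dimethylsilane | ICC[C@H]1O[C@]1(C)CC[C@@H](CC(OC)OC)C(=C)CO[Si](C)(C)C(C)(C)C
F7 | step 8 | (1R)-1-[(2S,5S)-5-(2,2-dimethoxyethyl)-2-methyl-6-methylideneoxepan-2-yl]-3-iodopropan-1-ol | C=C1CO[C@](C)([C@H](O)CCI)CC[C@H]1CC(OC)OC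
F8 | step 8 | (1R)-1-[(2S,5S)-5-(2,2-dimethoxyethyl)-2-methyl-6-methylideneoxepan-2-yl]-3-iodopropyl acetate | C=C1CO[C@](C)([C@H](OC(C)=O)CCI)CC[C@H]1CC(OC)OC
F9 | step 18 | (1R,4Z,7E)-4-methyl-1-[(2S,5S)-2-methyl-6-methylidene-7-oxo-5-(2-oxoethyl)oxepan-2-yl]-8-(tributylstannyl)nona-4,7-dien-1-yl acetate | C=C1C(=O)O[C@](C)([C@H](OC(C)=O)CC/C(C)=C\C/C=C(\C)[Sn](CCCC)(CCCC)CCCC)CC[C@H]1CC=O
F10 | step 18 | 2-[(4S,7S)-7-[(1R,4Z,7E)-1-acetoxy-4-methyl-8-(tributylstannyl)nona-4,7-dien-1-yl]-7-methyl-3-methylidene-2-oxooxepan-4-yl]acetic acid | C=C1C(=O)O[C@](C)([C@H](OC(C)=O)CC/C(C)=C\C/C=C(\C)[Sn](CCCC)(CCCC)CCCC)CC[C@H]1CC(=O)O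
F11 | step 18 | 2-[(4S,7S)-7-[(1R,4Z,7E)-1-acetoxy-4-methyl-8-(tributylstannyl)nona-4,7-dien-1-yl]-7-methyl-3-methylidene-2-oxooxepan-4-yl]acetyl chloride | C=C1C(=O)O[C@](C)([C@H](OC(C)=O)CC/C(C)=C\C/C=C(\C)[Sn](CCCC)(CCCC)CCCC)CC[C@H]1CC(=O)Cl
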